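**Plan**

- Retrosynthesis: once the two ring B allyl ethers and the C7 silyl ether are taken off, ring A is cut at C8–C8a, C4a–C5, C5–C6 and C7–C8 into a γ-pyranonyl diazomethyl ketone and a prenyl siloxyalkyne.
- Enabling feature: ring A is a 5,7-dioxygenated benzene with its prenyl group on C6 between the two oxygens, fused to the pyranone along C4a–C8a. This is the 2-alkyl-3-siloxyphenol pattern that a vinylketene/siloxyalkyne benzannulation writes onto an alkene arm, here the C4a=C8a bond of the pyranone.
- Ring C is cut at O1–C8a and C4a–C8a (diethyl oxalate), at the C3–prenyl bond (prenyl bromide) and at C3–C4 (ethyl acetate), back to 2,4-dihydroxyacetophenone, which supplies ring B, C2 and C3.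
- Forward order: ring B is present from the start, the prenyl diketone chain is built, ring C is closed as a pyranone ester and turned into the diazoketone, ring A is grown last in one operation, then the silyl and allyl groups are removed.
- Stereochemistry: the target has no stereocentre and no stereogenic double bond. The only selectivity to be won is regiochemical (6-prenyl, not 8-prenyl), and the polarisation of the siloxyalkyne sets it.

Key step: step 9

Assumption: the ring B phenols are carried as allyl ethers instead of acetals, because ring C is closed with acid and the final unmasking should be neutral next to prenyl/phenol pairs; diazomethane is used as an ethereal solution prepared beforehand from N-methyl-N-nitroso-p-toluenesulfonamide.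

**Route**

Step 1
Reactants: 1 2,4-dihydroxyacetophenone
Product: 2 1-[2,4-bis(allyloxy)phenyl]ethanone
Conditions: allyl bromide, K2CO3, DMF, 60 °C
Reagents that add atoms: allyl bromide, C=CCBr
Why: Williamson etherification with a reactive allylic halide in DMF should alkylate both the free and the hydrogen-bonded phenol, giving ethers that tolerate the strong base, acid and light of later steps and leave under neutral zerovalent-palladium conditions.

Step 2
Reactants: 2 1-[2,4-bis(allyloxy)phenyl]ethanone
Product: 3 1-[2,4-bis(allyloxy)phenyl]butane-1,3-dione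
Conditions: NaH, EtOAc, THF, reflux; aq. HCl work-up
Reagents that add atoms: ethyl acetate, CCOC(C)=O
Why: Crossed Claisen condensation in which the methyl ketone enolate is acetylated by ethyl acetate and the equilibrium is pulled over by irreversible deprotonation of the β-diketone by NaH.

Step 3
Reactants: 3 1-[2,4-bis(allyloxy)phenyl]butane-1,3-dione; 4 prenyl bromide (1-bromo-3-methylbut-2-ene)
Product: 5 1-[2,4-bis(allyloxy)phenyl]-2-(3-methylbut-2-enyl)butane-1,3-dione
Conditions: K2CO3, acetone, rt
Reagents that add atoms: none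
Why: C-alkylation of the soft β-diketone enolate by an allylic bromide under mild carbonate conditions is the usual way to 2-prenyl-1,3-diketones; the one stereocentre formed is racemic, enolisable and is erased when ring C closes.

Step 4
Reactants: 5 1-[2,4-bis(allyloxy)phenyl]-2-(3-methylbut-2-enyl)butane-1,3-dione; 6 diethyl oxalate
Product: 8 ethyl 6-[2,4-bis(allyloxy)phenyl]-5-(3-methylbut-2-enyl)-4-oxo-4H-pyran-2-carboxylate, via triketo ester 7 (not isolated)
Conditions: LiN(i-Pr)2 (3.2 equiv), THF, −78 → −20 °C; 6, −78 °C; aq. HCl; then p-TsOH·H2O (cat.), toluene, 60 °C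
Reagents that add atoms: none
Why: Claisen-type γ-acylation of the β-diketone dianion should occur at its only terminal methyl group with the very electrophilic oxalate, and the resulting 1,3,5-triketone cyclodehydrates to the 4-pyranone under acid mild enough to spare the allyl ethers and the prenyl alkene.

Step 5
Reactants: 8 ethyl 6-[2,4-bis(allyloxy)phenyl]-5-(3-methylbut-2-enyl)-4-oxo-4H-pyran-2-carboxylate
Product: 9 6-[2,4-bis(allyloxy)phenyl]-5-(3-methylbut-2-enyl)-4-oxo-4H-pyran-2-carboxylic acid
Conditions: LiOH·H2O, THF/H2O, 0 °C; then 1 M HCl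
Reagents that add atoms: lithium hydroxide, [Li+].[OH-] (supplies the carboxyl oxygen)
Why: Saponification of an ester activated by the ring oxygen and the vinylogous carbonyl should be fast at 0 °C, and any ring-opened triketo acid would reclose on acidification.

Step 6
Reactants: 9 6-[2,4-bis(allyloxy)phenyl]-5-(3-methylbut-2-enyl)-4-oxo-4H-pyran-2-carboxylic acid
Product: 11 1-{6-[2,4-bis(allyloxy)phenyl]-5-(3-methylbut-2-enyl)-4-oxo-4H-pyran-2-yl}-2-diazoethanone, via mixed carbonic anhydride 10 (not isolated)
Conditions: i-BuOCOCl, N-methylmorpholine, THF, −15 °C; then CH2N2 (Et2O solution), 0 °C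
Reagents that add atoms: diazomethane, C=[N+]=[N-]; isobutyl chloroformate, CC(C)COC(=O)Cl (its atoms stay only in intermediate 10)
Why: Arndt–Eistert-type acylation of diazomethane through the mixed carbonic anhydride avoids HCl, which would threaten the prenyl alkene, and the carbonate leaving group takes up the proton so that only a small excess of diazomethane meets the electron-poor pyranone.

Step 7
Reactants: 12 4-methylpent-3-enoic acid
Product: 13 ethyl 4-methylpent-3-enoate
Conditions: EtI, K2CO3, DMF, rt
Reagents that add atoms: ethyl iodide, CCI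
Why: Carboxylate O-alkylation under weakly basic conditions avoids the acid-promoted lactonisation and double-bond migration that a Fischer esterification of this β,γ-unsaturated acid would risk.

Step 8
Reactants: 13 ethyl 4-methylpent-3-enoate
Product: 16 triisopropyl(5-methylhex-4-en-1-ynyloxy)silane, via lithium dibromoenolate 14 (not isolated), via lithium ynolate 15 (not isolated)
Conditions: CH2Br2, lithium 2,2,6,6-tetramethylpiperidide, THF, −78 °C; LiN(SiMe3)2; n-BuLi, −78 °C → rt; i-Pr3SiCl, −78 °C → rt
Reagents that add atoms: dibromomethane, BrCBr; chlorotriisopropylsilane, CC(C)[Si](Cl)(C(C)C)C(C)C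
Why: Kowalski ester homologation, in which addition of dibromomethyllithium, enolisation and bromine–lithium exchange trigger the carbenoid 1,2-shift to the ynolate, whose O-silylation by the bulky chlorosilane gives a siloxyalkyne stable enough to purify.

Step 9
Reactants: 11 1-{6-[2,4-bis(allyloxy)phenyl]-5-(3-methylbut-2-enyl)-4-oxo-4H-pyran-2-yl}-2-diazoethanone; 16 triisopropyl(5-methylhex-4-en-1-ynyloxy)silane
Product: 21 2-[2,4-bis(allyloxy)phenyl]-5-hydroxy-3,6-bis(3-methylbut-2-enyl)-7-(triisopropylsilyloxy)-4H-chromen-4-one, via pyranonylketene 17 (not isolated), via cyclobutenone 18 (not isolated), via dienylketene 19 (not isolated), via cyclohexadienone 20 (not isolated)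
Conditions: 16 (1.5 equiv), hν (300 nm, Pyrex), ClCH2CH2Cl, 25 °C; then 80 °C
Reagents that add atoms: none
Why: Irradiation expels N2 and the pyranonyl group migrates (Wolff rearrangement, C8–C8a) to give ketene 17, whose carbonyl carbon is attacked by the nucleophilic prenyl-bearing carbon of ynol ether 16, so the [2+2] cycloaddition gives cyclobutenone 18 with C5–C6 and C7–C8 in place. Four-electron electrocyclic opening of 18 by light or heat gives dienylketene 19, the ketene carbon then bonds to the pyranone C–H carbon (C4a–C5), and enolisation of dione 20 gives phenol 21. The closest known reaction type is the photochemical Wolff version of the Danheiser benzannulation of alkenyl, aryl and heteroaryl diazomethyl ketones with siloxyalkynes; here the weakly aromatic C4a=C8a bond of the γ-pyranone takes the place of the alkene arm, a substrate for which no direct example is known. Ring A closes by a thermally allowed disrotatory six-electron electrocyclisation followed by tautomerisation, driven by aromatisation and by the hydrogen bond from the C5 hydroxyl to the C4 carbonyl. No stereocentre persists, since those of 18 and 20 are racemic and vanish on ring opening and enolisation. The selectivity needed is regiochemical, prenyl at C6 and silyloxy at C7 instead of an 8-prenyl isomer; the oxygen-induced polarisation of the siloxyalkyne secures it, and closure can only occur at the single pyranone carbon next to the ketene-bearing one.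

Step 10
Reactants: 21 2-[2,4-bis(allyloxy)phenyl]-5-hydroxy-3,6-bis(3-methylbut-2-enyl)-7-(triisopropylsilyloxy)-4H-chromen-4-one
Product: 22 2-[2,4-bis(allyloxy)phenyl]-5,7-dihydroxy-3,6-bis(3-methylbut-2-enyl)-4H-chromen-4-one
Conditions: Bu4NF, AcOH, THF, 0 °C
Reagents that add atoms: none
Why: Fluoride-induced cleavage of the aryl silyl ether, buffered with acetic acid so the 7-phenoxide is not left under basic conditions, should leave the allyl ethers and prenyl groups untouched.

Step 11
Reactants: 22 2-[2,4-bis(allyloxy)phenyl]-5,7-dihydroxy-3,6-bis(3-methylbut-2-enyl)-4H-chromen-4-one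
Product: 23 cudraflavone C
Conditions: Pd(PPh3)4 (cat.), morpholine, THF, rt
Reagents that add atoms: none
Why: Tsuji–Trost deallylation, in which zerovalent palladium ionises the aryl allyl ethers and morpholine traps the π-allyl complex irreversibly, is a neutral unmasking that avoids acid-induced chroman formation between a prenyl group and a neighbouring phenol.

**Compound list**

1 | 2,4-dihydroxyacetophenone | CC(=O)c1ccc(O)cc1O | starting material
2 | 1-[2,4-bis(allyloxy)phenyl]ethanone | CC(=O)c1ccc(OCC=C)cc1OCC=C | intermediate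
3 | 1-[2,4-bis(allyloxy)phenyl]butane-1,3-dione | CC(=O)CC(=O)c1ccc(OCC=C)cc1OCC=C | intermediate
4 | prenyl bromide (1-bromo-3-methylbut-2-ene) | CC(C)=CCBr | starting material
5 | 1-[2,4-bis(allyloxy)phenyl]-2-(3-methylbut-2-enyl)butane-1,3-dione (racemic) | CC(=O)C(CC=C(C)C)C(=O)c1ccc(OCC=C)cc1OCC=C | intermediate
6 | diethyl oxalate | CCOC(=O)C(=O)OCC | starting material
7 | ethyl 6-[2,4-bis(allyloxy)phenyl]-5-(3-methylbut-2-enyl)-2,4,6-trioxohexanoate (racemic, drawn as the keto form) | CCOC(=O)C(=O)CC(=O)C(CC=C(C)C)C(=O)c1ccc(OCC=C)cc1OCC=C | intermediate (not isolated)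
8 | ethyl 6-[2,4-bis(allyloxy)phenyl]-5-(3-methylbut-2-enyl)-4-oxo-4H-pyran-2-carboxylate | CCOC(=O)c1cc(=O)c(CC=C(C)C)c(-c2ccc(OCC=C)cc2OCC=C)o1 | intermediate
9 | 6-[2,4-bis(allyloxy)phenyl]-5-(3-methylbut-2-enyl)-4-oxo-4H-pyran-2-carboxylic acid | OC(=O)c1cc(=O)c(CC=C(C)C)c(-c2ccc(OCC=C)cc2OCC=C)o1 | intermediate
10 | mixed anhydride of acid 9 and isobutyl carbonic acid | CC(C)COC(=O)OC(=O)c1cc(=O)c(CC=C(C)C)c(-c2ccc(OCC=C)cc2OCC=C)o1 | intermediate (not isolated)
11 | 1-{6-[2,4-bis(allyloxy)phenyl]-5-(3-methylbut-2-enyl)-4-oxo-4H-pyran-2-yl}-2-diazoethanone | [N-]=[N+]=CC(=O)c1cc(=O)c(CC=C(C)C)c(-c2ccc(OCC=C)cc2OCC=C)o1 | intermediate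
12 | 4-methylpent-3-enoic acid | CC(C)=CCC(=O)O | starting material
13 | ethyl 4-methylpent-3-enoate | CCOC(=O)CC=C(C)C | intermediate
14 | lithium 1,1-dibromo-5-methylhexa-1,4-dien-2-olate | [Li+].[O-]C(CC=C(C)C)=C(Br)Br | intermediate (not isolated)
15 | lithium 5-methylhex-4-en-1-yn-1-olate | [Li+].[O-]C#CCC=C(C)C | intermediate (not isolated)
16 | triisopropyl(5-methylhex-4-en-1-ynyloxy)silane | CC(C)=CCC#CO[Si](C(C)C)(C(C)C)C(C)C | intermediate
17 | 2-{6-[2,4-bis(allyloxy)phenyl]-5-(3-methylbut-2-enyl)-4-oxo-4H-pyran-2-yl}ethen-1-one | O=C=Cc1cc(=O)c(CC=C(C)C)c(-c2ccc(OCC=C)cc2OCC=C)o1 | intermediate (not isolated)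
18 | 4-{6-[2,4-bis(allyloxy)phenyl]-5-(3-methylbut-2-enyl)-4-oxo-4H-pyran-2-yl}-2-(3-methylbut-2-enyl)-3-(triisopropylsilyloxy)cyclobut-2-en-1-one (racemic) | O=C1C(CC=C(C)C)=C(O[Si](C(C)C)(C(C)C)C(C)C)C1c1cc(=O)c(CC=C(C)C)c(-c2ccc(OCC=C)cc2OCC=C)o1 | intermediate (not isolated)
19 | (3E)-4-{6-[2,4-bis(allyloxy)phenyl]-5-(3-methylbut-2-enyl)-4-oxo-4H-pyran-2-yl}-2-(3-methylbut-2-enyl)-3-(triisopropylsilyloxy)buta-1,3-dien-1-one, ketene carbon and pyranone cis | CC(C)[Si](C(C)C)(C(C)C)O/C(C(CC=C(C)C)=C=O)=C/c1cc(=O)c(CC=C(C)C)c(-c2ccc(OCC=C)cc2OCC=C)o1 | intermediate (not isolated)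
20 | 2-[2,4-bis(allyloxy)phenyl]-3,6-bis(3-methylbut-2-enyl)-7-(triisopropylsilyloxy)-4aH-chromene-4,5-dione (racemic) | O=C1C(CC=C(C)C)=C(O[Si](C(C)C)(C(C)C)C(C)C)C=C2OC(-c3ccc(OCC=C)cc3OCC=C)=C(CC=C(C)C)C(=O)C12 | intermediate (not isolated)
21 | 2-[2,4-bis(allyloxy)phenyl]-5-hydroxy-3,6-bis(3-methylbut-2-enyl)-7-(triisopropylsilyloxy)-4H-chromen-4-one | CC(C)=CCc1c(O[Si](C(C)C)(C(C)C)C(C)C)cc2oc(-c3ccc(OCC=C)cc3OCC=C)c(CC=C(C)C)c(=O)c2c1O | intermediate
22 | 2-[2,4-bis(allyloxy)phenyl]-5,7-dihydroxy-3,6-bis(3-methylbut-2-enyl)-4H-chromen-4-one | CC(C)=CCc1c(O)cc2oc(-c3ccc(OCC=C)cc3OCC=C)c(CC=C(C)C)c(=O)c2c1O | intermediate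
23 | cudraflavone C, 2-(2,4-dihydroxyphenyl)-5,7-dihydroxy-3,6-bis(3-methylbut-2-enyl)-4H-chromen-4-one | CC(C)=CCc1c(O)cc2oc(-c3ccc(O)cc3O)c(CC=C(C)C)c(=O)c2c1O | target

**Count**

Total steps: 11. Longest linear sequence: 9 steps (steps 1–6, 9, 10, 11); steps 7 and 8 form the two-step side branch to the siloxyalkyne.

**Steps most likely to fail**

1. Step 9. The 2-aryl-4-pyranone chromophore, and later the flavone product, may absorb the light in competition with the diazoketone, and the pyranone may photoisomerise, so that the Wolff rearrangement stays incomplete or unclean. The fallback makes the same ketene in the dark. It sets out from diazoketone 11: a Wolff rearrangement catalysed by silver benzoate (PhCO2Ag, Et3N, THF/H2O, dark, rt), with water as the trap, should give {6-[2,4-bis(allyloxy)phenyl]-5-(3-methylbut-2-enyl)-4-oxo-4H-pyran-2-yl}acetic acid F1, kept cold to avoid decarboxylation. Oxalyl chloride with catalytic DMF in CH2Cl2 at 0 °C then gives {6-[2,4-bis(allyloxy)phenyl]-5-(3-methylbut-2-enyl)-4-oxo-4H-pyran-2-yl}acetyl chloride F2. Slow addition of Et3N to F2 and siloxyalkyne 16 in toluene at rt dehydrochlorinates F2, and the fallback comes back to the route at pyranonylketene 17, which is carried thermally (80–110 °C) through 18, 19 and 20 to 21. Acid chloride dehydrohalogenation, ketene/ynol ether [2+2] cycloaddition and thermal cyclobutenone benzannulation are all established reaction types.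

2. Step 8. The doubly activated α-protons of the β,γ-unsaturated ester may be removed by the carbenoid and amide bases faster than dibromomethyllithium adds, and the skipped enyne may migrate under the strongly basic conditions. The fallback sets out from prenyl bromide 4: copper-catalysed coupling with ethynylmagnesium bromide (HC≡CMgBr, CuBr·SMe2 cat., THF, 0 °C) should give 5-methylhex-4-en-1-yne F3. n-BuLi at −78 °C gives lithium 5-methylhex-4-en-1-yn-1-ide F4, and oxidation of this acetylide by LiOOt-Bu (from t-BuOOH and LiN(SiMe3)2, THF, −78 → 0 °C) comes back to the route at lithium ynolate 15, which is silylated with i-Pr3SiOTf to 16.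

3. Step 4. Dianion formation may be incomplete, the hindered 2-prenyl diketone may suffer retro-Claisen cleavage or add twice to the oxalate, and the acid closure may be accompanied by cyclisation of the prenyl alkene onto an enol oxygen. The fallback joins the same chain from the other end. It sets out from diethyl oxalate 6: Claisen condensation with commercial 6-methylhept-5-en-2-one (NaOEt, EtOH, 0 °C → rt) at the methyl group should give ethyl 8-methyl-2,4-dioxonon-7-enoate F5. Separately, methyl 2,4-dihydroxybenzoate with allyl bromide and K2CO3 in DMF gives methyl 2,4-bis(allyloxy)benzoate F6. The dianion of F5 (NaH, then LiN(i-Pr)2, THF, −78 → 0 °C) is aroylated at C5 by F6, and the fallback comes back to the route at triketo ester 7, which is closed to 8 with p-TsOH as in step 4.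

**Further compounds**

F1 | step 9 | {6-[2,4-bis(allyloxy)phenyl]-5-(3-methylbut-2-enyl)-4-oxo-4H-pyran-2-yl}acetic acid | OC(=O)Cc1cc(=O)c(CC=C(C)C)c(-c2ccc(OCC=C)cc2OCC=C)o1
F2 | step 9 | {6-[2,4-bis(allyloxy)phenyl]-5-(3-methylbut-2-enyl)-4-oxo-4H-pyran-2-yl}acetyl chloride | ClC(=O)Cc1cc(=O)c(CC=C(C)C)c(-c2ccc(OCC=C)cc2OCC=C)o1
F3 | step 8 | 5-methylhex-4-en-1-yne | C#CCC=C(C)C
F4 | step 8 | lithium 5-methylhex-4-en-1-yn-1-ide | [Li+].[C-]#CCC=C(C)C
F5 | step 4 | ethyl 8-methyl-2,4-dioxonon-7-enoate | CCOC(=O)C(=O)CC(=O)CCC=C(C)C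
F6 | step 4 | methyl 2,4-bis(allyloxy)benzoate | COC(=O)c1ccc(OCC=C)cc1OCC=C
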